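**Retrosynthetic overview**
1. The target is reached by hydrogenolysis of nine benzyl ethers in 18, which comes from double galloylation (O3 and O7) of 5,3′,4′-tri-O-benzylcatechin 16. O7 is kept apart from O5 as a MOM ether from the aldehyde stage on.
2. O3 and both stereocentres (C2, C3) come from one syn-hydroboration/oxidation of the flav-2-ene 13 (C2=C3 enol ether) with the (+)-α-pinene-derived IpcBH2.
3. Ring C of 13 is made by a [3+3] union of bromide 8 (ring A) and ketone 10 (ring B): C3–C4 by enolate C-benzylation and O1–C8a by copper-catalysed enolate O-arylation, in one pot.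
4. Enabling feature: O1–C2–C3 of ring C is the O–C=C unit of the enolate of the ring B methyl ketone (O1 and C3 both nucleophilic, 1,3-related through C2), while C4 and C8a are a benzylic carbon and the ring A carbon ortho to it, i.e. a 2-bromobenzyl bromide.
5. Ring order: rings A and B are bought as benzenes (1 and 9); ring C is the only ring formed, in step 8.

Key step: step 8

Assumption: in step 9 the sense of induction is taken to follow that of 1-arylcycloalkenes, where the (+)-α-pinene-derived IpcBH2 gives (1S,2R)-trans-2-arylcycloalkanols, which maps onto (2R,3S) here; if the ring oxygen reversed it, the reagent from (−)-α-pinene would be used.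

**Route**

Step 1
Reactants: 1 1-bromo-3,5-dimethoxybenzene
Product: 3 2-bromo-4,6-dimethoxybenzaldehyde, via aryl iminium salt 2 (not isolated)
Conditions: POCl3, DMF, 0 → 90 °C; then ice–water
Reagents that add atoms: N,N-dimethylformamide, CN(C)C=O (formyl carbon; also the Me2N group of 2); water, O (carbonyl oxygen of 3); phosphoryl chloride, O=P(Cl)(Cl)Cl (chloride of 2 only)
Why: Vilsmeier–Haack formylation, in which the chloroiminium ion attacks the carbon para to one methoxy group and ortho to the other (next to bromine) rather than the more crowded carbon between the two methoxy groups, and hydrolysis of 2 frees the aldehyde.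

Step 2
Reactants: 3 2-bromo-4,6-dimethoxybenzaldehyde
Product: 4 2-bromo-4,6-dihydroxybenzaldehyde
Conditions: BBr3, CH2Cl2, −78 °C → rt; then H2O
Reagents that add atoms: none
Why: Lewis acid O-demethylation with BBr3 should cleave both aryl methyl ethers while the aryl bromide persists and the aldehyde is regenerated on aqueous work-up.

Step 3
Reactants: 4 2-bromo-4,6-dihydroxybenzaldehyde
Product: 5 2-bromo-6-hydroxy-4-(methoxymethoxy)benzaldehyde
Conditions: MOMCl (1.05 equiv), K2CO3, acetone, 0 °C → rt
Reagents that add atoms: chloromethyl methyl ether, COCCl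
Why: Williamson-type O-alkylation that should be selective for the 4-OH, because the 6-OH is held in an intramolecular hydrogen bond to the formyl group, as is usual for 2,4-dihydroxybenzaldehydes.

Step 4
Reactants: 5 2-bromo-6-hydroxy-4-(methoxymethoxy)benzaldehyde
Product: 6 2-(benzyloxy)-6-bromo-4-(methoxymethoxy)benzaldehyde
Conditions: BnBr, K2CO3, DMF, 60 °C
Reagents that add atoms: benzyl bromide, BrCc1ccccc1
Why: Williamson etherification under more forcing conditions should alkylate the remaining hydrogen-bonded phenol, the MOM acetal being stable to base.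

Step 5
Reactants: 6 2-(benzyloxy)-6-bromo-4-(methoxymethoxy)benzaldehyde
Product: 7 [2-(benzyloxy)-6-bromo-4-(methoxymethoxy)phenyl]methanol
Conditions: NaBH4, MeOH–THF, 0 °C
Reagents that add atoms: none
Why: Chemoselective hydride reduction of the aldehyde; aryl bromide, benzyl ether and MOM acetal are inert to NaBH4.

Step 6
Reactants: 7 [2-(benzyloxy)-6-bromo-4-(methoxymethoxy)phenyl]methanol
Product: 8 1-(benzyloxy)-3-bromo-2-(bromomethyl)-5-(methoxymethoxy)benzene
Conditions: CBr4, PPh3, CH2Cl2, 0 °C; filtered through basic alumina and used at once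
Reagents that add atoms: carbon tetrabromide, BrC(Br)(Br)Br
Why: Appel reaction (SN2 displacement of the alkoxyphosphonium by bromide) under neutral conditions that should spare the acid-labile MOM acetal.

Step 7
Reactants: 9 1-(3,4-dihydroxyphenyl)ethanone
Product: 10 1-[3,4-bis(benzyloxy)phenyl]ethanone
Conditions: BnBr, K2CO3, DMF, 60 °C
Reagents that add atoms: benzyl bromide, BrCc1ccccc1
Why: Double Williamson etherification of the catechol.

Step 8
Reactants: 8 1-(benzyloxy)-3-bromo-2-(bromomethyl)-5-(methoxymethoxy)benzene; 10 1-[3,4-bis(benzyloxy)phenyl]ethanone (1.2 equiv)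
Product: 13 5-(benzyloxy)-2-[3,4-bis(benzyloxy)phenyl]-7-(methoxymethoxy)-4H-chromene, via lithium enolate 11 (not isolated), via bromo ketone 12 (not isolated)
Conditions: LiN(SiMe3)2, THF, −78 °C; 8, −78 → 0 °C; then NaOtBu, CuI (10 mol %), 1,10-phenanthroline (20 mol %), toluene, 100 °C (THF distilled off); pH 7 work-up, Et3N-deactivated silica
Reagents that add atoms: lithium bis(trimethylsilyl)amide, [Li+].C[Si](C)(C)[N-][Si](C)(C)C (lithium of 11 only; no reagent atom other than hydrogen stays in 13)
Why: Proposed new method: the lithium enolate 11 is C-benzylated by the sp3 bromide of 8 in an SN2 step (C3–C4), NaOtBu then regenerates the enolate of ketone 12, and its oxygen is arylated at C8a by monovalent copper through oxidative addition into the aryl C–Br bond and C–O reductive elimination (Ullmann-type O1–C8a bond), so that two known halves are merged in one pot on an unstabilised aryl methyl ketone. The closest known reaction type is the CuI-catalysed domino C-benzylation/O-arylation of 2-bromobenzyl bromides with β-keto esters to 4H-chromenes, together with the CuI-catalysed cyclisation of 2-haloaryl ketone enolates to benzofurans. Ring C closes by a six-membered ipso-substitution at C8a (6-exo with respect to the breaking C–Br bond) from the Z-enolate, in which O1 and C4 are cis on C2=C3. No stereocentre is formed; the step delivers the C2=C3 enol ether on which step 9 sets C2 and C3. The selectivities needed are mono-C-alkylation over O- or bis-alkylation, secured by the covalent lithium enolate in THF at low temperature used in slight excess, and O- over C-arylation, secured because C-arylation at C3 would have to close a four-membered ring.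

Step 9
Reactants: 13 5-(benzyloxy)-2-[3,4-bis(benzyloxy)phenyl]-7-(methoxymethoxy)-4H-chromene
Product: 15 (2R,3S)-5-(benzyloxy)-2-[3,4-bis(benzyloxy)phenyl]-7-(methoxymethoxy)chroman-3-ol, via dialkylborane 14 (not isolated)
Conditions: IpcBH2 [from (+)-α-pinene, BF3-free stock solution], THF, −25 °C; then NaOH, H2O2, 0 °C → rt
Reagents that add atoms: hydrogen peroxide, OO (oxygen at C3 of 15); monoisopinocampheylborane, C[C@@H]1[C@H]2C[C@H](C2(C)C)C[C@H]1B (boron and isopinocampheyl group of 14 only)
Why: Asymmetric hydroboration–oxidation of a trisubstituted aryl enol ether, in which boron adds to C3 (β to O1, away from the aryl group) and hydrogen to C2 on the same face so that ring B and boron end up trans, the isopinocampheyl group selects the face as it does for 1-arylcycloalkenes, and oxidation with retention should give the (2R,3S) trans alcohol.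

Step 10
Reactants: 15 (2R,3S)-5-(benzyloxy)-2-[3,4-bis(benzyloxy)phenyl]-7-(methoxymethoxy)chroman-3-ol
Product: 16 (2R,3S)-5-(benzyloxy)-2-[3,4-bis(benzyloxy)phenyl]chromane-3,7-diol
Conditions: HCl (3 M in MeOH), THF, 40 °C
Reagents that add atoms: none
Why: Acid-catalysed acetal exchange with methanol should cleave the phenolic MOM ether while the benzyl ethers and the two stereocentres are untouched under these mild conditions.

Step 11
Reactants: 16 (2R,3S)-5-(benzyloxy)-2-[3,4-bis(benzyloxy)phenyl]chromane-3,7-diol; 17 3,4,5-tris(benzyloxy)benzoic acid (2.5 equiv)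
Product: 18 (2R,3S)-5-(benzyloxy)-2-[3,4-bis(benzyloxy)phenyl]chromane-3,7-diyl bis[3,4,5-tris(benzyloxy)benzoate]
Conditions: DCC, DMAP, CH2Cl2, 0 °C → rt
Reagents that add atoms: none
Why: Steglich esterification, in which DMAP-catalysed acyl transfer from the O-acylisourea should acylate both the phenol O7 and the secondary alcohol O3 without touching the stereocentres.

Step 12
Reactants: 18 (2R,3S)-5-(benzyloxy)-2-[3,4-bis(benzyloxy)phenyl]chromane-3,7-diyl bis[3,4,5-tris(benzyloxy)benzoate]
Product: 19 target
Conditions: H2 (1 atm), Pd(OH)2/C, THF–EtOAc, rt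
Reagents that add atoms: none
Why: Catalytic hydrogenolysis of all nine benzyl ethers in a non-nucleophilic medium should leave the alkyl and aryl gallate esters and both stereocentres intact.

**Compound list**
1 | 1-bromo-3,5-dimethoxybenzene | COc1cc(Br)cc(OC)c1 | starting material
2 | N-[(2-bromo-4,6-dimethoxyphenyl)methylidene]-N-methylmethanaminium chloride | COc1cc(OC)c(C=[N+](C)C)c(Br)c1.[Cl-] | intermediate
3 | 2-bromo-4,6-dimethoxybenzaldehyde | COc1cc(OC)c(C=O)c(Br)c1 | intermediate
4 | 2-bromo-4,6-dihydroxybenzaldehyde | Oc1cc(O)c(C=O)c(Br)c1 | intermediate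
5 | 2-bromo-6-hydroxy-4-(methoxymethoxy)benzaldehyde | COCOc1cc(O)c(C=O)c(Br)c1 | intermediate
6 | 2-(benzyloxy)-6-bromo-4-(methoxymethoxy)benzaldehyde | COCOc1cc(OCc2ccccc2)c(C=O)c(Br)c1 | intermediate
7 | [2-(benzyloxy)-6-bromo-4-(methoxymethoxy)phenyl]methanol | COCOc1cc(OCc2ccccc2)c(CO)c(Br)c1 | intermediate
8 | 1-(benzyloxy)-3-bromo-2-(bromomethyl)-5-(methoxymethoxy)benzene | COCOc1cc(OCc2ccccc2)c(CBr)c(Br)c1 | intermediate
9 | 1-(3,4-dihydroxyphenyl)ethanone | CC(=O)c1ccc(O)c(O)c1 | starting material
10 | 1-[3,4-bis(benzyloxy)phenyl]ethanone | CC(=O)c1ccc(OCc2ccccc2)c(OCc2ccccc2)c1 | intermediate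
11 | lithium 1-[3,4-bis(benzyloxy)phenyl]ethenolate | [Li+].[O-]C(=C)c1ccc(OCc2ccccc2)c(OCc2ccccc2)c1 | intermediate
12 | 3-[2-(benzyloxy)-6-bromo-4-(methoxymethoxy)phenyl]-1-[3,4-bis(benzyloxy)phenyl]propan-1-one | O=C(CCc1c(Br)cc(OCOC)cc1OCc1ccccc1)c1ccc(OCc2ccccc2)c(OCc2ccccc2)c1 | intermediate
13 | 5-(benzyloxy)-2-[3,4-bis(benzyloxy)phenyl]-7-(methoxymethoxy)-4H-chromene | COCOc1cc(OCc3ccccc3)c2c(c1)OC(c1ccc(OCc3ccccc3)c(OCc3ccccc3)c1)=CC2 | intermediate
14 | [(2S,3S)-5-(benzyloxy)-2-[3,4-bis(benzyloxy)phenyl]-7-(methoxymethoxy)chroman-3-yl](isopinocampheyl)borane, isopinocampheyl from (+)-α-pinene | C[C@@H]1[C@H]2C[C@H](C2(C)C)C[C@H]1B[C@H]3Cc4c(OCc5ccccc5)cc(OCOC)cc4O[C@@H]3c6ccc(OCc7ccccc7)c(OCc8ccccc8)c6 | intermediate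
15 | (2R,3S)-5-(benzyloxy)-2-[3,4-bis(benzyloxy)phenyl]-7-(methoxymethoxy)chroman-3-ol | COCOc1cc(OCc3ccccc3)c2c(c1)O[C@H](c1ccc(OCc3ccccc3)c(OCc3ccccc3)c1)[C@@H](O)C2 | intermediate
16 | (2R,3S)-5-(benzyloxy)-2-[3,4-bis(benzyloxy)phenyl]chromane-3,7-diol | Oc1cc(OCc3ccccc3)c2c(c1)O[C@H](c1ccc(OCc3ccccc3)c(OCc3ccccc3)c1)[C@@H](O)C2 | intermediate
17 | 3,4,5-tris(benzyloxy)benzoic acid | OC(=O)c1cc(OCc2ccccc2)c(OCc2ccccc2)c(OCc2ccccc2)c1 | starting material
18 | (2R,3S)-5-(benzyloxy)-2-[3,4-bis(benzyloxy)phenyl]chromane-3,7-diyl bis[3,4,5-tris(benzyloxy)benzoate] | O=C(Oc1cc(OCc3ccccc3)c2c(c1)O[C@H](c1ccc(OCc3ccccc3)c(OCc3ccccc3)c1)[C@@H](OC(=O)c1cc(OCc3ccccc3)c(OCc3ccccc3)c(OCc3ccccc3)c1)C2)c1cc(OCc2ccccc2)c(OCc2ccccc2)c(OCc2ccccc2)c1 | intermediate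
19 | target, (2R,3S) | O=C(Oc1cc(O)c2c(c1)O[C@H](c1ccc(O)c(O)c1)[C@@H](OC(=O)c1cc(O)c(O)c(O)c1)C2)c1cc(O)c(O)c(O)c1 | target

**Totals**
Total step count: 12. Longest linear sequence: 11 steps (steps 1–6 and 8–12).

**Steps most likely to fail**

Step 8 (proposed new method). What may go wrong: O- or bis-alkylation of the enolate, self-alkylation of the electron-rich benzylic bromide before it is captured, intermolecular coupling or protodebromination outrunning ring closure, and hydrolysis of the enol ether during isolation. The fallback sets out from aldehyde 6 and ketone 10 and uses known chemistry. Claisen–Schmidt condensation (KOH, EtOH–THF, rt) should give (E)-3-[2-(benzyloxy)-6-bromo-4-(methoxymethoxy)phenyl]-1-[3,4-bis(benzyloxy)phenyl]prop-2-en-1-one F1. Its enone would be reduced 1,4 with catalytic [(Ph3P)CuH]6 and PhSiH3 in toluene to give ketone 12, now isolated and purified. Ring C would then be closed in a separate palladium-catalysed intramolecular enolate O-arylation (Pd2(dba)3, bis[2-(diphenylphosphino)phenyl] ether, Cs2CO3, toluene, 100 °C), which comes back to the route at 13.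

Step 9. What may go wrong: insufficient discrimination of the two alkene faces by the chiral borane, β-elimination of the β-aryloxyborane with opening of ring C, and acid-promoted hydration of the enol ether. The fallback sets out from 13 and gives up reagent control for resolution. Hydroboration with achiral BH3·SMe2 (THF, 0 °C), then NaOH/H2O2, should give the racemic trans alcohol, that is 15 together with (2S,3R)-5-(benzyloxy)-2-[3,4-bis(benzyloxy)phenyl]-7-(methoxymethoxy)chroman-3-ol F2. The two would be separated by preparative chromatography on a cellulose tris(3,5-dimethylphenylcarbamate) phase, and the route is rejoined at 15.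

Step 6. What may go wrong: ionisation of the electron-rich benzylic bromide, leading to self-alkylation or hydrolysis before use. The fallback sets out from alcohol 7 and ketone 10 and avoids any benzylic halide. Hydrogen-borrowing α-alkylation ([Cp*IrCl2]2, KOH, toluene, 110 °C) dehydrogenates 7 to 6, condenses it to the chalcone F1 and re-hydrogenates it in the flask, and should give ketone 12 directly. The second stage of step 8 (NaOtBu, CuI, 1,10-phenanthroline, toluene, 100 °C) then comes back to the route at 13. No compound outside the lists is isolated (F0).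

**Further compounds**
F1 | step 8 | (E)-3-[2-(benzyloxy)-6-bromo-4-(methoxymethoxy)phenyl]-1-[3,4-bis(benzyloxy)phenyl]prop-2-en-1-one | O=C(/C=C/c1c(Br)cc(OCOC)cc1OCc1ccccc1)c1ccc(OCc2ccccc2)c(OCc2ccccc2)c1
F2 | step 9 | (2S,3R)-5-(benzyloxy)-2-[3,4-bis(benzyloxy)phenyl]-7-(methoxymethoxy)chroman-3-ol | COCOc1cc(OCc3ccccc3)c2c(c1)O[C@@H](c1ccc(OCc3ccccc3)c(OCc3ccccc3)c1)[C@H](O)C2
F0 | step 6 | none | none
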